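Abbreviations: TBS = tert-butyldimethylsilyl; TMS = trimethylsilyl; Bn = benzyl; DCC = N,N'-dicyclohexylcarbodiimide; ArBnCO, ArHCO and ArSiCO = the 4-benzyloxy-, 4-hydroxy- and 4-(TBS-oxy)-2-methoxy-6-methylbenzoyl groups. Positions C1–C8a are the isochromene positions of target 29 and are kept for its precursors.

## The problem

Target 29 is a 6,7-dihydro-1H-isochromen-8(5H)-one. A 2H-pyran (C1, O2, C3, C4) is fused across the C4a=C8a double bond to a cyclohexenone (ring A, C5–C8), and C3 carries an (E)-propenyl group, so that O2–C3=C4–C4a=C8a–C8=O is one conjugated dienyl ether–enone. The only stereocentres are the neighbours C6 (S, secondary alcohol) and C7 (R, quaternary, with a methyl and an aroyloxy group), and the two oxygens are trans. C7 is fully substituted and lies between the ketone and the carbinol, so neither centre can be corrected later; the pair is too remote from the flat pyran to control anything else and is best set in one event on a prochiral ring A. The C7 ester joins a 2,6-disubstituted benzoic acid to a tertiary α-keto carbon, a bond that acylation cannot be trusted to make. The fragile points are the β-hydroxy ketone through a quaternary carbon (retro-aldol at C6–C7 and O7→O6 acyl shift in base), the enol ether (hydration in aqueous acid), the diene (no late hydrogenation), the free phenol and the acidic o-toluate methyl group. The feature that opens the structure is that C4a and C8a are the β- and α-carbons of the C8 enone and each bears exactly one pyran carbon (C4 and C1). Because C7 has no hydrogen, that ketone gives a single enolate, and an enone, an alkynyl nucleophile and formaldehyde account for the whole skeleton.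

## Retrosynthesis

**O2–C3 (29 ⇒ 28).** Cutting the enol ether C–O bond turns C3–C4 into an alkyne and the pyran into the open enynol 28, an isomer of 29. A C1–O2 cut would need a C3 enol oxygen to be alkylated and would invite carbocyclisation instead. The forward reaction must be a 6-endo addition of the C1 hydroxyl to C3, which is the δ-carbon of the enynone and carries the propenyl group.

**Silyl groups and the C4a=C8a bond (28 ⇒ 27 ⇒ 25).** Restoring three silyl ethers gives 27. Adding hydrogen across C4a=C8a gives the saturated ketone 25, whose α- and β-carbons are sp3 and each carry one carbon substituent: the retron of a conjugate addition followed by an aldol. The forward dehydrogenation has only one possible direction of enolisation.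

**C4a–C4 and C8a–C1 (25 ⇒ 24 ⇒ 16 + 19 + 20).** Both pyran carbons are removed in one cut, leaving the monocyclic enone 16, the enyne 19 and formaldehyde 20. A stepwise alkynylation followed by regeneration of the enolate, or hydroxymethylation of the enone first, would cost steps and give a poorer acceptor. The forward reaction has to deliver an alkynyl group 1,4 to an s-trans enone and capture the resulting enolate at carbon.

**Enone and silyl ethers (16 ⇒ 14 ⇒ 13).** The enone comes from ketone 14 by dehydrogenation toward its only CH2 α-carbon, and 14 from ketol 13 by silylation of both hydroxyls.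

**C6–H (13 ⇒ 12 ⇒ 11).** Removing the carbinol hydrogen gives the achiral dione 12, which has a mirror plane through C7. Reduction of one enantiotopic carbonyl from one face sets C6 and C7 together, which no stepwise approach to a quaternary centre can match. The benzyl ether of 11 is exchanged here because no alkene is yet present.

**C7–O (11 ⇒ 9 + 8).** The ester is cut between the ring carbon and oxygen, giving the enolate of dione 9 and the diaroyl peroxide 8 as an electrophilic oxygen source. The alternative acyl–oxygen cut would require acylating a tertiary alcohol with a doubly ortho-substituted acid. Here the hindrance helps, since it shields the peroxide carbonyls from acyl transfer.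

**The aroyl unit (8 ⇒ 4 + 6 ⇒ 3 ⇒ 1).** The O–O-linked dimer 8 is cut at one acyl–oxygen bond into acid 4 and its own peroxy acid 6, which is made from 4 through the acid chloride. Assembling the peroxide from these two defined halves under neutral, anhydrous conditions keeps the electron-rich product away from aqueous alkali. Acid 4 comes from methyl orsellinate 1 by differentiating its two phenols: the free C4 hydroxyl is benzylated, the chelated C2 hydroxyl methylated, and the hindered ester of 3 saponified.

**The enyne (19 ⇒ 17).** One-carbon homologation of (E)-but-2-enal 17 with a lithiated silyldiazomethane gives the terminal alkyne directly and keeps the alkene geometry of a cheap starting material. No acetylide and no alkyl halide is formed on the way, so the volatile enyne 19 can be taken into the nickel-catalysed step as a distilled ethereal solution.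

## Roads not taken

**Alternative 1: benzoate ring built last.** The cut is through the arene bonds C1'–C2' and C6'–C5': the ester is carried as the C7 but-2-ynoate A1, which reacts as a dienophile with the silyloxy ketene-acetal diene A2 in hot toluene. Loss of methanol and desilylation give A3, the 6-O-TBS ether of 29. Its merit is real: the acyl group on the tertiary oxygen is small and linear, so the hindered-ester problem disappears, the arene substitution pattern follows from the diene polarity, and A3 is one desilylation from the target. Its weak points are the following: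
- A1 is the complete, sensitive dienyl ether–enone, which would be heated with a very electron-rich diene for a sluggish internal alkynoate.
- The core offers competing π-systems to both partners.
- The methanol and acid released on aromatisation threaten the enol ether.
- A1 still has to be made by acylating a tertiary α-keto carbinol next to a differentiated C6 oxygen.

On the ester bond this road is the better one. The chosen plan answers by forming C7–O from the enolate side at the symmetric dione stage (step 5), where hindrance does not matter, and then uses the shielded aroate as a robust spectator; no thermal step follows once the chromophore exists.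

**Alternative 2: amine-catalysed aldol forming C6–C7.** The cut is the C6–C7 bond. A cinchona-derived primary amine with an acid co-catalyst converts the ketone of the racemic keto aldehyde A4 into its C7 enamine, which closes ring A onto the aldehyde and gives ketol A5. This is small-molecule catalysis with no enzyme screening, the racemic centre of A4 converges through the planar enamine, and A5 differs from ketol 13 only in its aryl silyl ether, so one silylation would take it to 14 and into the route at step 9. Against it, the enamine must form at the more substituted, acyloxy-bearing α-carbon, which is slow; its geometry decides whether the hydroxyl is trans or cis to the ester; the aldehyde can enolise and self-condense; and A4 needs its own linear synthesis. If no ketoreductase gave the trans ketol, this road would be the stronger one. The chosen plan sets against it a short access to dione 12 from commercial 9 and the orsellinate-derived peroxide 8, and a stereo-defining step that forms no bond at a fully substituted carbon.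

**Alternative 3: singlet-oxygen Achmatowicz reaction.** The cut is O2–C1, with the pyran unveiled from a ring A-fused furyl carbinol A6. Sensitised singlet oxygen adds across the furan α-carbons C1 and C4, a sulfide reduces the endoperoxide to the cis-enedione, and the C3 hydroxyl closes on the C1 aldehyde to give lactol A7. The step is very mild, metal-free, and creates the C4a=C8a unsaturation and the pyran together, which is better than the palladium dehydrogenation used here. Its weakness for this target is the oxidation pattern of A7: C1 is a lactol and not a methylene, C4 is a ketone and not a methine, and C3 is an sp3 stereocentre that 29 does not have. Reaching 29 would need lactol reduction, removal of the C4 oxygen and introduction of C3=C4 on a labile enedione. The propenyl group, with its allylic hydrogens, is also a substrate for the ene reaction of singlet oxygen. The chosen plan sets against this an exact match of oxidation state: formaldehyde delivers C1 as CH2–O and the alkyne delivers C3/C4 at the enol ether level, so the ring closure is an isomerisation.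

Key step: step 11

Assumptions:
- Formaldehyde 20 is used as the monomer, generated by thermal cracking of commercial paraformaldehyde just before use.
- A ketoreductase that gives ketol 13 is taken to be identifiable by screening a commercial enzyme panel.
- Adduct 24 is drawn as the expected major diastereomer; its C4a and C8a epimers converge on 27.
- Enyne 19 is handled as a dried, assayed solution in Et2O, the solvent of step 11.

## Route

**Step 1**
Reactants: 1 methyl orsellinate (methyl 2,4-dihydroxy-6-methylbenzoate)
Product: 3 methyl 4-(benzyloxy)-2-methoxy-6-methylbenzoate, via monobenzyl ether 2 (not isolated)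
Conditions: BnBr (1.0 equiv), K2CO3, DMF, rt; then MeI, 50 °C
Reagents that add atoms: benzyl bromide, BrCc1ccccc1; iodomethane, CI
Why: Williamson etherification; the C2 hydroxyl is hydrogen-bonded to the ester carbonyl and stays inert at room temperature, so only the C4 phenol is benzylated, and warming with iodomethane then alkylates the chelated phenol in the same pot.

**Step 2**
Reactants: 3 methyl 4-(benzyloxy)-2-methoxy-6-methylbenzoate
Product: 4 4-(benzyloxy)-2-methoxy-6-methylbenzoic acid
Conditions: KOH, DMSO/H2O, 90 °C; then aq. HCl
Reagents that add atoms: potassium hydroxide, [K+].[OH-]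
Why: Saponification of a doubly ortho-substituted methyl ester needs forcing hydroxide; the benzyl and methyl aryl ethers are inert to it, which is why the phenol is carried as a benzyl ether at this stage.

**Step 3**
Reactants: 4 4-(benzyloxy)-2-methoxy-6-methylbenzoic acid
Product: 6 4-(benzyloxy)-2-methoxy-6-methylperoxybenzoic acid, via acid chloride 5 (not isolated)
Conditions: (COCl)2, DMF (cat.), CH2Cl2, rt; then H2O2 (30% aq., large excess), NaOH, MgSO4, 1,4-dioxane/H2O, 0–10 °C; then cold dil. H2SO4
Reagents that add atoms: hydrogen peroxide, OO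
Why: Standard peroxy acid synthesis from an acid chloride and alkaline hydrogen peroxide: the hydroperoxide anion, an α-effect nucleophile, outruns hydroxide at the hindered carbonyl, and the large excess of H2O2 keeps the peroxycarboxylate from being acylated a second time. The peroxy acid is kept cold and used at once.

**Step 4**
Reactants: 4 4-(benzyloxy)-2-methoxy-6-methylbenzoic acid; 6 4-(benzyloxy)-2-methoxy-6-methylperoxybenzoic acid
Product: 8 bis[4-(benzyloxy)-2-methoxy-6-methylbenzoyl] peroxide, via O-acylisourea 7 (not isolated)
Conditions: DCC (1.05 equiv), CH2Cl2/Et2O, 0 °C; filtration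
Reagents that add atoms: none
Why: Carbodiimide condensation of a carboxylic acid with a peroxy acid, an established neutral route to diacyl peroxides: acid 4 adds to DCC to give O-acylisourea 7, whose acyl carbon is attacked by the small, α-effect peroxy oxygen of 6 with loss of the urea. One molecule each of 4 and 6 gives the symmetric peroxide without aqueous alkali; it is kept cold and used at once.

**Step 5**
Reactants: 9 2-methylcyclohexane-1,3-dione; 8 bis[4-(benzyloxy)-2-methoxy-6-methylbenzoyl] peroxide
Product: 11 2-methyl-2-(ArBnCO-oxy)cyclohexane-1,3-dione, via sodium enolate 10 (not isolated)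
Conditions: NaH, THF/DMF, 0 °C; then 8, 0 °C → rt; aq. HCl work-up
Reagents that add atoms: none
Why: Electrophilic α-acyloxylation of a stabilised 1,3-dicarbonyl enolate by a diacyl peroxide: the enolate carbon attacks a peroxide oxygen and expels the carboxylate, while the two ortho substituents keep the enolate off the carbonyl carbons. The product is achiral, so the quaternary carbon is formed without a stereochemical question, and the released acid 4 is recovered for steps 3 and 4.

**Step 6**
Reactants: 11 2-methyl-2-(ArBnCO-oxy)cyclohexane-1,3-dione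
Product: 12 2-methyl-2-(ArHCO-oxy)cyclohexane-1,3-dione
Conditions: H2 (1 atm), Pd/C (palladium on carbon), EtOAc, rt
Reagents that add atoms: none
Why: Hydrogenolysis of the aryl benzyl ether; the ketones and the tertiary alkyl aroate are untouched and no alkene is yet present.

**Step 7**
Reactants: 12 2-methyl-2-(ArHCO-oxy)cyclohexane-1,3-dione
Product: 13 (2R,3S)-3-hydroxy-2-methyl-2-(ArHCO-oxy)cyclohexan-1-one (hydroxyl trans to the ester)
Conditions: ketoreductase (panel-selected), NADP+ (cat.), i-PrOH, KH2PO4/K2HPO4 buffer pH 7, DMSO, 30 °C
Reagents that add atoms: none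
Why: Enzymatic desymmetrising reduction of a 2,2-disubstituted cyclohexane-1,3-dione, a known reaction class for 2-alkyl and 2-alkoxy congeners. The enzyme reduces one enantiotopic carbonyl from the face that carries the ester, which sets C6 (S) and, through the choice of carbonyl, the quaternary C7 (R) in the same event.

**Step 8**
Reactants: 13 (2R,3S)-3-hydroxy-2-methyl-2-(ArHCO-oxy)cyclohexan-1-one
Product: 14 (2R,3S)-2-methyl-2-(ArSiCO-oxy)-3-(TBS-oxy)cyclohexan-1-one
Conditions: TBSOTf (2.5 equiv), 2,6-lutidine, CH2Cl2, −78 → 0 °C
Reagents that add atoms: tert-butyldimethylsilyl trifluoromethanesulfonate, CC(C)(C)[Si](C)(C)OS(=O)(=O)C(F)(F)F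
Why: The silyl triflate with a hindered pyridine base silylates the phenol and the neopentyl-type secondary alcohol at low temperature, without enolising the ketone or triggering retro-aldol opening of the ketol.

**Step 9**
Reactants: 14 (2R,3S)-2-methyl-2-(ArSiCO-oxy)-3-(TBS-oxy)cyclohexan-1-one
Product: 16 (5S,6R)-6-methyl-6-(ArSiCO-oxy)-5-(TBS-oxy)cyclohex-2-en-1-one, via trimethylsilyl enol ether 15 (not isolated)
Conditions: TMSOTf, Et3N, CH2Cl2, 0 °C; then Pd(OAc)2, MeCN, rt
Reagents that add atoms: none
Why: Saegusa–Ito dehydrogenation: soft enolisation can go only toward the CH2 group because the other α-carbon is quaternary, and Pd(OAc)2 turns the silyl enol ether into the enone by β-hydride elimination. Amide bases are avoided because the o-toluate methyl group and the α-acyloxy ketone are both base-sensitive.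

**Step 10**
Reactants: 17 (E)-but-2-enal
Product: 19 (E)-pent-3-en-1-yne, via diazoalkene 18 (not isolated)
Conditions: TMSCHN2 (Et2O solution), n-BuLi (heptane), n-Bu2O, −78 °C; then 17, −78 → 0 °C; H2O; distillation (19 collected with the Et2O)
Reagents that add atoms: (trimethylsilyl)diazomethane, C[Si](C)(C)C=[N+]=[N-]
Why: Aldehyde-to-alkyne homologation by the Colvin rearrangement: lithiated (trimethylsilyl)diazomethane adds 1,2 to the enal, Peterson-type loss of lithium trimethylsilanolate gives diazoalkene 18, and loss of N2 with a 1,2-hydride shift of the alkylidene carbene gives the terminal alkyne with the (E)-alkene untouched. No acetylide or alkyl halide is formed, and the high-boiling medium lets the volatile enyne be distilled with the ether away from the silicon by-products.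

**Step 11**
Reactants: 16 (5S,6R)-6-methyl-6-(ArSiCO-oxy)-5-(TBS-oxy)cyclohex-2-en-1-one; 19 (E)-pent-3-en-1-yne; 20 formaldehyde
Product: 24 (2R,3S,5S,6S)-6-(hydroxymethyl)-2-methyl-2-(ArSiCO-oxy)-5-[(E)-pent-3-en-1-ynyl]-3-(TBS-oxy)cyclohexan-1-one (alkynyl trans to hydroxymethyl and anti to the C6 silyloxy group), via lithium (E)-pent-3-en-1-ynide 21 (not isolated), via dimethyl[(E)-pent-3-en-1-ynyl]alane 22 (not isolated), via dimethylaluminium enolate 23 (not isolated)
Conditions: 19 (Et2O solution), n-BuLi, Et2O, −40 → 0 °C; Me2AlCl; Ni(acac)2 (10 mol %), iBu2AlH (10 mol %), Et2O, 0 °C; 16, −5 °C; then CH2O gas (20), −40 → 0 °C; aq. KNaC4H4O6 (potassium sodium tartrate)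
Reagents that add atoms: none
Why: Deprotonation of 19 to acetylide 21 and transmetalation with Me2AlCl give alane 22; Ni(acac)2 is reduced by iBu2AlH to zerovalent nickel, which engages the s-trans enone 16 (the uncatalysed six-centre alkynylalane pathway needs an s-cis enone), takes the alkynyl group from aluminium and delivers it to C4a, releasing the dimethylaluminium enolate 23. Because C7 is quaternary, 23 is a single regioisomer that cannot equilibrate, and it adds through carbon to monomeric formaldehyde 20 in an aluminium-bound aldol that forms C8a–C1; hydrolysis of the aluminium alkoxide gives 24. The closest known reaction type is the nickel-catalysed conjugate addition of alkynyl(dimethyl)alanes to cyclic enones combined with aldehyde capture of the metal enolate, a three-component enone coupling. No ring is closed. At C4a the alkynyl group should enter axially on the half-chair anti to the C6 silyloxy group (the trans-3,5 preference of 5-substituted cyclohexenones), and at C8a formaldehyde should approach anti to the new alkynyl group; both centres are erased in step 13, so any diastereomer mixture is carried on. The selectivities that matter are 1,4- over 1,2-addition (nickel catalysis, and a carbonyl flanked by the quaternary C7), alkynyl over methyl transfer (inherent to mixed alkynylalanes) and C- over O-capture of formaldehyde (normal for aluminium enolates). The doubly ortho-substituted aroate makes an α'-acyloxy enolate tolerable, since its carbonyl is shielded from the alane and from intramolecular attack by C8a, and the silyl ethers are inert.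

**Step 12**
Reactants: 24 (2R,3S,5S,6S)-6-(hydroxymethyl)-2-methyl-2-(ArSiCO-oxy)-5-[(E)-pent-3-en-1-ynyl]-3-(TBS-oxy)cyclohexan-1-one
Product: 25 (2R,3S,5S,6S)-2-methyl-2-(ArSiCO-oxy)-5-[(E)-pent-3-en-1-ynyl]-3-(TBS-oxy)-6-[(TBS-oxy)methyl]cyclohexan-1-one
Conditions: TBSCl, imidazole, CH2Cl2, 0 °C → rt
Reagents that add atoms: tert-butyldimethylsilyl chloride, CC(C)(C)[Si](C)(C)Cl
Why: Silylation of the only free hydroxyl; protection blocks retro-aldol loss of formaldehyde and keeps the oxygen away from palladium in the next step.

**Step 13**
Reactants: 25 (2R,3S,5S,6S)-2-methyl-2-(ArSiCO-oxy)-5-[(E)-pent-3-en-1-ynyl]-3-(TBS-oxy)-6-[(TBS-oxy)methyl]cyclohexan-1-one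
Product: 27 (5S,6R)-6-methyl-6-(ArSiCO-oxy)-3-[(E)-pent-3-en-1-ynyl]-5-(TBS-oxy)-2-[(TBS-oxy)methyl]cyclohex-2-en-1-one, via trimethylsilyl enol ether 26 (not isolated)
Conditions: TMSOTf, Et3N, CH2Cl2, 0 °C → rt; then Pd(OAc)2, MeCN, rt
Reagents that add atoms: none
Why: Second Saegusa–Ito dehydrogenation: the ketone can enolise only toward C8a, and palladium on C8a eliminates the propargylic C4a hydrogen to give the conjugated tetrasubstituted enynone, erasing both centres made in step 11. Elimination toward the silyloxymethyl carbon would give an unconjugated enol ether and is disfavoured.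

**Step 14**
Reactants: 27 (5S,6R)-6-methyl-6-(ArSiCO-oxy)-3-[(E)-pent-3-en-1-ynyl]-5-(TBS-oxy)-2-[(TBS-oxy)methyl]cyclohex-2-en-1-one
Product: 28 (5S,6R)-5-hydroxy-2-(hydroxymethyl)-6-methyl-6-(ArHCO-oxy)-3-[(E)-pent-3-en-1-ynyl]cyclohex-2-en-1-one
Conditions: HF·pyridine (excess), pyridine/THF, 0 °C → rt
Reagents that add atoms: none
Why: Fluoride cleavage of the primary, secondary and aryl silyl ethers under buffered acidic conditions, which never generate the C6 alkoxide that would start acyl shift or retro-aldol. The hindered aroate is stable, and any 29 formed by early cyclisation is carried forward.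

**Step 15**
Reactants: 28 (5S,6R)-5-hydroxy-2-(hydroxymethyl)-6-methyl-6-(ArHCO-oxy)-3-[(E)-pent-3-en-1-ynyl]cyclohex-2-en-1-one
Product: 29 (6S,7R)-6-hydroxy-7-methyl-8-oxo-3-[(E)-prop-1-enyl]-5,6,7,8-tetrahydro-1H-isochromen-7-yl 4-hydroxy-2-methoxy-6-methylbenzoate
Conditions: Ph3PAuNTf2 (5 mol %), CH2Cl2, rt
Reagents that add atoms: none
Why: Monovalent gold activates the alkyne and the cis-disposed C1 hydroxyl adds anti at C3 (6-endo-dig), followed by protodeauration. C3 is the δ-carbon of the enynone and bears the propenyl group, so it is the electrophilic alkyne terminus, and neither the C6 hydroxyl nor the phenol can reach the alkyne.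

## Compound list

1 | methyl orsellinate (methyl 2,4-dihydroxy-6-methylbenzoate) | COC(=O)c1c(C)cc(O)cc1O | starting material
2 | methyl 4-(benzyloxy)-2-hydroxy-6-methylbenzoate | COC(=O)c1c(C)cc(OCc2ccccc2)cc1O | intermediate
3 | methyl 4-(benzyloxy)-2-methoxy-6-methylbenzoate | COC(=O)c1c(C)cc(OCc2ccccc2)cc1OC | intermediate
4 | 4-(benzyloxy)-2-methoxy-6-methylbenzoic acid | OC(=O)c1c(C)cc(OCc2ccccc2)cc1OC | intermediate
5 | 4-(benzyloxy)-2-methoxy-6-methylbenzoyl chloride | ClC(=O)c1c(C)cc(OCc2ccccc2)cc1OC | intermediate
6 | 4-(benzyloxy)-2-methoxy-6-methylperoxybenzoic acid | OOC(=O)c1c(C)cc(OCc2ccccc2)cc1OC | intermediate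
7 | N,N'-dicyclohexyl-O-[4-(benzyloxy)-2-methoxy-6-methylbenzoyl]isourea | O=C(OC(=NC1CCCCC1)NC1CCCCC1)c1c(C)cc(OCc2ccccc2)cc1OC | intermediate
8 | bis[4-(benzyloxy)-2-methoxy-6-methylbenzoyl] peroxide | O=C(OOC(=O)c1c(C)cc(OCc2ccccc2)cc1OC)c1c(C)cc(OCc2ccccc2)cc1OC | intermediate
9 | 2-methylcyclohexane-1,3-dione | CC1C(=O)CCCC1=O | starting material
10 | sodium 2-methyl-3-oxocyclohex-1-en-1-olate | CC1=C([O-])CCCC1=O.[Na+] | intermediate
11 | 2-methyl-2-(ArBnCO-oxy)cyclohexane-1,3-dione | CC1(OC(=O)c2c(C)cc(OCc3ccccc3)cc2OC)C(=O)CCCC1=O | intermediate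
12 | 2-methyl-2-(ArHCO-oxy)cyclohexane-1,3-dione | CC1(OC(=O)c2c(C)cc(O)cc2OC)C(=O)CCCC1=O | intermediate
13 | (2R,3S)-3-hydroxy-2-methyl-2-(ArHCO-oxy)cyclohexan-1-one | O=C1[C@](C)(OC(=O)c2c(C)cc(O)cc2OC)[C@@H](O)CCC1 | intermediate
14 | (2R,3S)-2-methyl-2-(ArSiCO-oxy)-3-(TBS-oxy)cyclohexan-1-one | O=C1[C@](C)(OC(=O)c2c(C)cc(O[Si](C)(C)C(C)(C)C)cc2OC)[C@@H](O[Si](C)(C)C(C)(C)C)CCC1 | intermediate
15 | (5S,6R)-6-methyl-6-(ArSiCO-oxy)-5-(TBS-oxy)-1-(TMS-oxy)cyclohex-1-ene | C[Si](C)(C)OC=1[C@](C)(OC(=O)c2c(C)cc(O[Si](C)(C)C(C)(C)C)cc2OC)[C@@H](O[Si](C)(C)C(C)(C)C)CCC=1 | intermediate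
16 | (5S,6R)-6-methyl-6-(ArSiCO-oxy)-5-(TBS-oxy)cyclohex-2-en-1-one | C1=CC(=O)[C@](C)(OC(=O)c2c(C)cc(O[Si](C)(C)C(C)(C)C)cc2OC)[C@@H](O[Si](C)(C)C(C)(C)C)C1 | intermediate
17 | (E)-but-2-enal | C/C=C/C=O | starting material
18 | (3E)-1-diazopenta-1,3-diene | C/C=C/C=C=[N+]=[N-] | intermediate
19 | (E)-pent-3-en-1-yne | C/C=C/C#C | intermediate
20 | formaldehyde (monomer, from paraformaldehyde) | C=O | starting material
21 | lithium (E)-pent-3-en-1-ynide | [Li]C#C/C=C/C | intermediate
22 | dimethyl[(E)-pent-3-en-1-ynyl]alane | C[Al](C)C#C/C=C/C | intermediate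
23 | dimethylaluminium (3S,5S,6R)-6-methyl-6-(ArSiCO-oxy)-3-[(E)-pent-3-en-1-ynyl]-5-(TBS-oxy)cyclohex-1-en-1-olate | C[Al](C)OC=1[C@](C)(OC(=O)c2c(C)cc(O[Si](C)(C)C(C)(C)C)cc2OC)[C@@H](O[Si](C)(C)C(C)(C)C)C[C@H](C#C/C=C/C)C=1 | intermediate
24 | (2R,3S,5S,6S)-6-(hydroxymethyl)-2-methyl-2-(ArSiCO-oxy)-5-[(E)-pent-3-en-1-ynyl]-3-(TBS-oxy)cyclohexan-1-one | O=C1[C@](C)(OC(=O)c2c(C)cc(O[Si](C)(C)C(C)(C)C)cc2OC)[C@@H](O[Si](C)(C)C(C)(C)C)C[C@H](C#C/C=C/C)[C@H]1CO | intermediate
25 | (2R,3S,5S,6S)-2-methyl-2-(ArSiCO-oxy)-5-[(E)-pent-3-en-1-ynyl]-3-(TBS-oxy)-6-[(TBS-oxy)methyl]cyclohexan-1-one | O=C1[C@](C)(OC(=O)c2c(C)cc(O[Si](C)(C)C(C)(C)C)cc2OC)[C@@H](O[Si](C)(C)C(C)(C)C)C[C@H](C#C/C=C/C)[C@H]1CO[Si](C)(C)C(C)(C)C | intermediate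
26 | (3R,5S,6R)-6-methyl-6-(ArSiCO-oxy)-3-[(E)-pent-3-en-1-ynyl]-5-(TBS-oxy)-2-[(TBS-oxy)methyl]-1-(TMS-oxy)cyclohex-1-ene | C[Si](C)(C)OC=1[C@](C)(OC(=O)c2c(C)cc(O[Si](C)(C)C(C)(C)C)cc2OC)[C@@H](O[Si](C)(C)C(C)(C)C)C[C@H](C#C/C=C/C)C=1CO[Si](C)(C)C(C)(C)C | intermediate
27 | (5S,6R)-6-methyl-6-(ArSiCO-oxy)-3-[(E)-pent-3-en-1-ynyl]-5-(TBS-oxy)-2-[(TBS-oxy)methyl]cyclohex-2-en-1-one | O=C1[C@](C)(OC(=O)c2c(C)cc(O[Si](C)(C)C(C)(C)C)cc2OC)[C@@H](O[Si](C)(C)C(C)(C)C)CC(C#C/C=C/C)=C1CO[Si](C)(C)C(C)(C)C | intermediate
28 | (5S,6R)-5-hydroxy-2-(hydroxymethyl)-6-methyl-6-(ArHCO-oxy)-3-[(E)-pent-3-en-1-ynyl]cyclohex-2-en-1-one | O=C1[C@](C)(OC(=O)c2c(C)cc(O)cc2OC)[C@@H](O)CC(C#C/C=C/C)=C1CO | intermediate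
29 | (6S,7R)-6-hydroxy-7-methyl-8-oxo-3-[(E)-prop-1-enyl]-5,6,7,8-tetrahydro-1H-isochromen-7-yl 4-hydroxy-2-methoxy-6-methylbenzoate | C/C=C/C1=CC2=C(CO1)C(=O)[C@](C)(OC(=O)c1c(C)cc(O)cc1OC)[C@@H](O)C2 | target

## Step count and uncertain steps

Total: 15 steps. Longest linear sequence: 14 steps (steps 1–9 and 11–15, from 1); the enyne 19 is made in one step (step 10) and joins at step 11.

**Step 11 (key step).** The most likely failures are incomplete capture of the aluminium enolate by formaldehyde, so that protonation on work-up gives only the conjugate adduct, and deactivation of the zerovalent nickel catalyst with slow direct 1,2-addition of the alane taking over. The fallback keeps both bonds but separates them and uses neither nickel nor an aluminium enolate. It sets out from 16 and 19 and returns at 24. Acetylide 21, made from 19 and n-BuLi as in the main step, is transmetalated with ZnBr2 to [(E)-pent-3-en-1-ynyl]zinc bromide F1, which adds 1,4 to 16 in the presence of TBSOTf (Et2O/THF, −40 °C) to give the tert-butyldimethylsilyl enol ether F2. A Mukaiyama aldol of F2 with aqueous formaldehyde, catalysed by Sc(OTf)3 in THF/H2O, then forms C8a–C1 and gives 24.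

**Step 7.** The panel may contain no enzyme that accepts the bulky aroate, or the accepted substrate may be reduced from the face anti to the ester, giving the cis ketol; steric and polar effects both favour that face for small hydride reagents. The fallback replaces desymmetrisation by resolution; it sets out from 12 and returns at 13. Chelation-controlled reduction with a limited charge of Zn(BH4)2 (Et2O, −20 °C), which ties the ketone to the C7 ester oxygen and sends hydride anti to the axial methyl group, should give the racemic trans ketol, that is 13 together with its enantiomer, the (2S,3R)-ketol F3. An immobilised lipase with vinyl acetate should then acetylate F3, the enantiomer predicted by the empirical size rule for secondary alcohols, to the (2S,3R)-acetate F4 and leave 13, which is separated and taken on to step 8.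

**Step 13.** Enol silylation of a ketone flanked by a quaternary and a tertiary carbon may be slow, divalent palladium may engage the enyne, and β-hydride elimination may stray toward the silyloxymethyl carbon. The fallback is a selenoxide elimination; it sets out from 25 through the same enol ether 26 and returns at 27. PhSeCl (CH2Cl2, −78 °C) should attack 26 anti to the alkynyl group and give the C8a phenylselanyl ketone F5, with selenium cis to the C4a hydrogen. Oxidation with H2O2/pyridine at 0 °C then eliminates syn toward C4a, because selenoxides avoid eliminating toward an oxygen-bearing carbon, and gives 27.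

**Step 15.** The hydroxyl may add 5-exo at C4, as simple (Z)-2-en-4-yn-1-ols tend to do under gold catalysis, leading to an alkylidene dihydrofuran or furan. The fallback fixes the regiochemistry by nucleophilic 1,6-addition; it sets out from 28 and returns at 29. Morpholine adds to the δ-carbon C3 of the enynone (THF, rt) to give the dienaminone F6. Mild acid (AcOH, CH2Cl2) then lets the C1 hydroxyl add to the C3 iminium carbon and expel morpholine, closing the pyran by an addition–elimination that can only give the six-membered ring.

**Step 5.** The electron-rich peroxide 8 may decompose by carboxy inversion before it meets the enolate, the carbodiimide coupling that makes it (step 4) may be slow at the doubly ortho-substituted acyl carbon, and part of the enolate may be lost by acyl transfer. The fallback uses a hypervalent iodine carrier and needs neither 6 nor 8; it sets out from 4 and 9 and returns at 11. Ligand exchange of PhI(OAc)2 with two equivalents of 4 (chlorobenzene, 50 °C, removal of acetic acid under reduced pressure) gives the bis(aroyloxy)iodobenzene F7, which transfers one aroyloxy group to the enol of 9 (MeCN, rt) in the established α-acyloxylation of 1,3-dicarbonyl compounds by [bis(acyloxy)iodo]arenes.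

## Further compounds

F1 | step 11 | [(E)-pent-3-en-1-ynyl]zinc bromide | Br[Zn]C#C/C=C/C
F2 | step 11 | (3S,5S,6R)-6-methyl-6-(ArSiCO-oxy)-3-[(E)-pent-3-en-1-ynyl]-1,5-bis(TBS-oxy)cyclohex-1-ene | CC(C)(C)[Si](C)(C)OC=1[C@](C)(OC(=O)c2c(C)cc(O[Si](C)(C)C(C)(C)C)cc2OC)[C@@H](O[Si](C)(C)C(C)(C)C)C[C@H](C#C/C=C/C)C=1
F3 | step 7 | (2S,3R)-3-hydroxy-2-methyl-2-(ArHCO-oxy)cyclohexan-1-one (enantiomer of 13) | O=C1[C@@](C)(OC(=O)c2c(C)cc(O)cc2OC)[C@H](O)CCC1
F4 | step 7 | (2S,3R)-3-acetoxy-2-methyl-2-(ArHCO-oxy)cyclohexan-1-one | O=C1[C@@](C)(OC(=O)c2c(C)cc(O)cc2OC)[C@H](OC(C)=O)CCC1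
F5 | step 13 | (2R,3S,5R,6S)-2-methyl-2-(ArSiCO-oxy)-5-[(E)-pent-3-en-1-ynyl]-6-(phenylselanyl)-3-(TBS-oxy)-6-[(TBS-oxy)methyl]cyclohexan-1-one | O=C1[C@](C)(OC(=O)c2c(C)cc(O[Si](C)(C)C(C)(C)C)cc2OC)[C@@H](O[Si](C)(C)C(C)(C)C)C[C@H](C#C/C=C/C)[C@]1([Se]c2ccccc2)CO[Si](C)(C)C(C)(C)C
F6 | step 15 | (5S,6R)-5-hydroxy-2-(hydroxymethyl)-6-methyl-6-(ArHCO-oxy)-3-[(3E)-2-(morpholin-4-yl)penta-1,3-dien-1-yl]cyclohex-2-en-1-one | C/C=C/C(=CC1=C(CO)C(=O)[C@](C)(OC(=O)c2c(C)cc(O)cc2OC)[C@@H](O)C1)N1CCOCC1
F7 | step 5 | bis[4-(benzyloxy)-2-methoxy-6-methylbenzoyloxy](phenyl)-λ3-iodane | O=C(O[I](OC(=O)c1c(C)cc(OCc2ccccc2)cc1OC)c1ccccc1)c1c(C)cc(OCc2ccccc2)cc1OC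
A1 | alternative 1 | (6S,7R)-7-methyl-8-oxo-3-[(E)-prop-1-enyl]-6-(TBS-oxy)-5,6,7,8-tetrahydro-1H-isochromen-7-yl but-2-ynoate | C/C=C/C1=CC2=C(CO1)C(=O)[C@](C)(OC(=O)C#CC)[C@@H](O[Si](C)(C)C(C)(C)C)C2
A2 | alternative 1 | 1,1-dimethoxy-3-(trimethylsilyloxy)buta-1,3-diene | C=C(O[Si](C)(C)C)C=C(OC)OC
A3 | alternative 1 | 6-O-TBS ether of 29 | C/C=C/C1=CC2=C(CO1)C(=O)[C@](C)(OC(=O)c3c(C)cc(O)cc3OC)[C@@H](O[Si](C)(C)C(C)(C)C)C2
A4 | alternative 2 | racemic 6-(ArSiCO-oxy)-5-oxoheptanal | CC(OC(=O)c1c(C)cc(O[Si](C)(C)C(C)(C)C)cc1OC)C(=O)CCCC=O
A5 | alternative 2 | (2R,3S)-3-hydroxy-2-methyl-2-(ArSiCO-oxy)cyclohexan-1-one | O=C1[C@](C)(OC(=O)c3c(C)cc(O[Si](C)(C)C(C)(C)C)cc3OC)[C@@H](O)CCC1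
A6 | alternative 3 | ring A-fused furyl carbinol: (5R,6S)-5-methyl-4-oxo-3-[(E)-1-hydroxybut-2-enyl]-6-(TBS-oxy)-4,5,6,7-tetrahydro-2-benzofuran-5-yl 4-(TBS-oxy)-2-methoxy-6-methylbenzoate (carbinol configuration as in A7) | C/C=C/[C@@H](O)c1occ2c1C[C@H](O[Si](C)(C)C(C)(C)C)[C@@](C)(OC(=O)c3c(C)cc(O[Si](C)(C)C(C)(C)C)cc3OC)C2=O
A7 | alternative 3 | 1-hydroxy-1H-isochromene-4,8-dione lactol (anomers at C1) | C/C=C/[C@H]1OC(O)C2=C(C1=O)C[C@H](O[Si](C)(C)C(C)(C)C)[C@@](C)(OC(=O)c3c(C)cc(O[Si](C)(C)C(C)(C)C)cc3OC)C2=O
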